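## Structural features

The target is a single oxolane ring (numbered O1, C2, C3, C4, C5) with three contiguous stereocentres. C3 carries the 3,4,5-trimethoxybenzoyl group, C4 a hydroxymethyl group and C5 the 3,4-dimethoxyphenyl ring; C2 is an unsubstituted CH2 next to O1. Decoding the SMILES gives (3R,4R,5R), which puts all three substituents on the same face of the ring (all-cis), the most crowded arrangement. C3 is alpha to the aryl ketone and enolisable, and epimerisation to the 3,4-trans isomer relieves strain, so base is excluded once a carbonyl group sits on C3. The C5–O1 bond is a benzylic ether para to a methoxy group: strong acid can ionise it and scramble C5, and hydrogenolysis can cleave it. The cis hydroxymethyl and ketone groups can also close to a bicyclic hemiketal, so long exposure to acid at the end is unwelcome. The two arenes are ordinary purchasable units; the real difficulty is the all-cis triad, with absolute control, on a ring that has no substituent at C2 to relay stereochemistry. The key step exploits two features: C3 bears an exocyclic carbonyl carbon with O1 two bonds away through C2, and C4–C5 joins a carbon with a CH2O arm to an aryl-substituted, oxygen-bearing carbon. This is the retron of a pinacol-terminated Prins cyclisation: C4–C5 from a Z alkene adding to an aryl oxocarbenium ion, C2–C3 from a ring-contracting 1,2-shift.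

## Logic of the disconnections

13 ⇒ 12. The O–H of the hydroxymethyl group on C4 is traced back to an O–Si bond. A free cis hydroxymethyl group would add to the carbonyl group on C3 and would not survive the Lewis-acid and organometallic steps, so it is masked from the start. Nothing is gained in skeleton; the demand is that the last step unmasks without base, because C3 is enolisable.

12 ⇒ 11 ⇒ 9 + 10. The bond between the carbonyl carbon and the trimethoxyphenyl ring is cut, by way of the carbinol oxidation level. This arene is not carried through the key step for a mechanistic reason: on the migration terminus it could trap the oxocarbenium ion in a six-membered Friedel–Crafts closure, and it would make the carbinol C–O bond tertiary, benzylic and allylic, hence easily ionised. The gain is that one arene leaves and the ring compound becomes an aldehyde that already holds the whole stereotriad. The demand is that carbonyl addition to 9 outruns enolisation at C3 and that the oxidation of 11 is not basic.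

9 ⇒ 8 (key). Two ring bonds are cut, C4–C5 and C2–C3, and C2 is reconnected to the formyl carbon, whose oxygen returns to C5 as the second acetal oxygen. The oxolane with three stereocentres becomes an acetal with one carbinol stereocentre and a Z alkene; ring, carbonyl group and all three ring stereocentres then arise in one operation. The forward step demands a chair transition state with an E oxocarbenium ion, a geometrically pure alkene, and a product that the Lewis acid does not enolise.

8 ⇒ 6 + 7. The two acetal C–O bonds are cut. This releases the dimethoxyphenyl ring as a purchased aldehyde and leaves a five-carbon diol. The forward step only has to form the five-membered acetal under acid too weak to trigger the rearrangement; the configuration of the acetal carbon does not matter, because that carbon becomes sp2 in the key step.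

6 ⇒ 5 ⇒ 4 ⇒ 3 ⇒ 1 + 2. In turn: the two C–O bonds of an isopropylidene acetal, the O–Si bond, the two C–H bonds of the allylic CH2 (ester reduction), and finally the C=C bond. The stereocentre then comes from the chiral pool and the Z geometry from one olefination. The demand is high Z selectivity, because the alkene geometry becomes the C4/C5 relationship, and no epimerisation of the alpha-alkoxy aldehyde 1.

## Other disconnections considered

Alternative 1: the route most chemists would draw first. Cuts: the exocyclic C3–C(=O) bond, C4–C5 and O1–C5. Forward: conjugate addition of a dithiane-masked trimethoxybenzoyl anion to the parent butenolide, trapping of the lactone enolate with 7 to give lactone A1, then lactone reduction, acid cyclo-etherification and dithiane removal. Grounds for preferring the chosen plan: the ether closure runs through a benzylic cation, so C5 is set under thermodynamic control. This points away from the all-cis isomer. The stereocentres are also set one at a time, the sequence is longer, and absolute control would need a chiral butenolide.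

Alternative 2: no skeletal bond is cut; the C3–H and C4–H bonds are made last. Forward: syn addition of hydrogen to the tetrasubstituted C3=C4 bond of 2,5-dihydrofuran A2, from the face opposite the C5 aryl group, which would give the all-cis triad directly. Grounds for preferring the chosen plan: in A2 the C5–O1 bond is both benzylic and allylic, and A2 is only two hydrogens away from a furan, so hydrogenolysis and disproportionation on the metal compete with a slow addition to a tetrasubstituted, cross-conjugated alkene. The key step would also build no part of the skeleton, and the absolute configuration would need a separate asymmetric step at C5.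

Alternative 3: cut C4–C5 only. Forward: Lewis-acid-mediated 1,3 O-to-C ring contraction of the seven-membered vinyl acetal A3, which recombines an aryl oxocarbenium ion with a tethered enolate to give a 5-aryl oxolane with a formyl group on C4 and the ester on C3. Grounds for preferring the chosen plan: the enolate carbon that becomes C4 stands next to the existing ester-bearing carbon, so bond formation should occur on the face away from the ester, giving the 3,4-trans series. The formyl and ester groups would then both need changes of oxidation level or identity, and enantioenriched A3 is not readily available.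

Key step: step 6

Assumption: the SMILES is taken at face value as the (3R,4R,5R) all-cis isomer.
Assumption: 10 is bought as a THF solution.

## Steps

Step 1
Reactants: 1 (R)-2,2-dimethyl-1,3-dioxolane-4-carbaldehyde; 2 methyl bis(2,2,2-trifluoroethyl)phosphonoacetate
Product: 3 methyl (2Z)-3-[(4S)-2,2-dimethyl-1,3-dioxolan-4-yl]prop-2-enoate
Conditions: KN(SiMe3)2, 18-crown-6, THF, −78 °C
Reagents that add atoms: none
Why: Still–Gennari variant of the Horner–Wadsworth–Emmons olefination; the trifluoroethyl phosphonate eliminates quickly from the kinetically formed adduct and gives the Z enoate. The dioxolane stereocentre is untouched; its descriptor changes from R to S only because the CIP priorities change.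

Step 2
Reactants: 3 methyl (2Z)-3-[(4S)-2,2-dimethyl-1,3-dioxolan-4-yl]prop-2-enoate
Product: 4 (2Z)-3-[(4S)-2,2-dimethyl-1,3-dioxolan-4-yl]prop-2-en-1-ol
Conditions: i-Bu2AlH (2.2 equiv), CH2Cl2, −78 °C; aqueous potassium sodium tartrate
Reagents that add atoms: none
Why: 1,2-reduction of an unsaturated ester by i-Bu2AlH; the Z alkene and the acetonide are not affected at low temperature.

Step 3
Reactants: 4 (2Z)-3-[(4S)-2,2-dimethyl-1,3-dioxolan-4-yl]prop-2-en-1-ol
Product: 5 tert-butyl({(2Z)-3-[(4S)-2,2-dimethyl-1,3-dioxolan-4-yl]prop-2-en-1-yl}oxy)diphenylsilane
Conditions: TBDPSCl, imidazole, CH2Cl2, 0 °C to rt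
Reagents that add atoms: tert-butyl(chloro)diphenylsilane, CC(C)(C)[Si](Cl)(c1ccccc1)c1ccccc1
Why: Silylation of a primary alcohol. The TBDPS ether survives aqueous acid, SnCl4 at low temperature, the Grignard reagent and the periodinane, its oxygen is a poor Lewis base, and it is removed at the end by fluoride without base.

Step 4
Reactants: 5 tert-butyl({(2Z)-3-[(4S)-2,2-dimethyl-1,3-dioxolan-4-yl]prop-2-en-1-yl}oxy)diphenylsilane
Product: 6 (2S,3Z)-5-[(tert-butyldiphenylsilyl)oxy]pent-3-ene-1,2-diol
Conditions: AcOH/H2O/THF (3:1:1), 40 °C
Reagents that add atoms: none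
Why: Acid hydrolysis of the isopropylidene acetal; the TBDPS ether is stable to aqueous acetic acid and the stereocentre is not involved.

Step 5
Reactants: 6 (2S,3Z)-5-[(tert-butyldiphenylsilyl)oxy]pent-3-ene-1,2-diol; 7 3,4-dimethoxybenzaldehyde
Product: 8 (4S)-4-{(1Z)-3-[(tert-butyldiphenylsilyl)oxy]prop-1-en-1-yl}-2-(3,4-dimethoxyphenyl)-1,3-dioxolane (both epimers at the acetal carbon)
Conditions: PPTS (cat.), benzene, reflux, Dean–Stark trap
Reagents that add atoms: none
Why: Acetalisation of a 1,2-diol with azeotropic removal of water; PPTS is too weak to start the rearrangement. The epimer mixture at the acetal carbon is immaterial, because that carbon becomes sp2 in step 6.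

Step 6
Reactants: 8 (4S)-4-{(1Z)-3-[(tert-butyldiphenylsilyl)oxy]prop-1-en-1-yl}-2-(3,4-dimethoxyphenyl)-1,3-dioxolane
Product: 9 (3R,4R,5R)-4-{[(tert-butyldiphenylsilyl)oxy]methyl}-5-(3,4-dimethoxyphenyl)oxolane-3-carbaldehyde (all-cis)
Conditions: SnCl4 (1.5 equiv), CH2Cl2, −78 to −20 °C; Et3N then aqueous NaHCO3 at −78 °C
Reagents that add atoms: none
Why: This is a pinacol-terminated Prins cyclisation of a 4-alkenyl-1,3-dioxolane to a 3-acyl oxolane, here ending in a formyl group. SnCl4 opens the acetal at the bond to the oxygen on the allylic carbon, leaving the aryl-stabilised oxocarbenium ion on the CH2–O oxygen; the alkene terminus attacks it through a six-membered chair (6-endo closure to an oxan-4-yl cation), and a 1,2-shift of the ring CH2 from the stannyloxy carbon to the cationic carbon then contracts the oxane to the oxolane and turns the former carbinol carbon into the aldehyde (a 2-oxonia-Cope/aldol sequence is the alternative description of the same bond changes). C5 is controlled by the E geometry of the oxocarbenium ion, which puts the aryl group equatorial. C4 is controlled by the Z alkene, which forces the CH2OSi group axial and hence cis to the aryl group. C3 is controlled by the shift itself: the migrating CH2 reaches the cationic carbon on the face it already occupies in the chair, so the formyl group ends on the same face as the other two substituents, giving the all-cis kinetic product. The absolute configuration comes from the (4S) centre of 8, the only stereocentre present: the chair with its C–O bond equatorial and its hydrogen axial avoids a 1,3-diaxial clash with the axial CH2OSi group, and that chair leads to (3R,4R,5R). The step needs chair over boat and C–C bond formation faster than enolisation of the product; the allylic strain of the Z alkene, the low temperature and the cold amine quench are meant to secure this.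

Step 7
Reactants: 9 (3R,4R,5R)-4-{[(tert-butyldiphenylsilyl)oxy]methyl}-5-(3,4-dimethoxyphenyl)oxolane-3-carbaldehyde; 10 3,4,5-trimethoxyphenylmagnesium bromide
Product: 11 [(3R,4R,5R)-4-{[(tert-butyldiphenylsilyl)oxy]methyl}-5-(3,4-dimethoxyphenyl)oxolan-3-yl](3,4,5-trimethoxyphenyl)methanol (both epimers at the carbinol carbon)
Conditions: THF, −78 °C; aqueous NH4Cl (9 used without chromatography)
Reagents that add atoms: none
Why: Grignard 1,2-addition to an aldehyde; an aryl Grignard reagent is a weak base toward the alpha C–H at −78 °C, so addition should outrun enolisation and C3 should keep its configuration. The new carbinol centre is formed as a mixture, which does not matter because step 8 removes it.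

Step 8
Reactants: 11 [(3R,4R,5R)-4-{[(tert-butyldiphenylsilyl)oxy]methyl}-5-(3,4-dimethoxyphenyl)oxolan-3-yl](3,4,5-trimethoxyphenyl)methanol
Product: 12 [(3R,4R,5R)-4-{[(tert-butyldiphenylsilyl)oxy]methyl}-5-(3,4-dimethoxyphenyl)oxolan-3-yl](3,4,5-trimethoxyphenyl)methanone
Conditions: Dess–Martin periodinane (1.3 equiv), CH2Cl2, 0 °C to rt
Reagents that add atoms: none
Why: Dess–Martin oxidation of a benzylic secondary alcohol to the aryl ketone under neutral to weakly acidic conditions; no base is present, so the enolisable C3 centre is not epimerised.

Step 9
Reactants: 12 [(3R,4R,5R)-4-{[(tert-butyldiphenylsilyl)oxy]methyl}-5-(3,4-dimethoxyphenyl)oxolan-3-yl](3,4,5-trimethoxyphenyl)methanone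
Product: 13 [(3R,4R,5R)-5-(3,4-dimethoxyphenyl)-4-(hydroxymethyl)oxolan-3-yl](3,4,5-trimethoxyphenyl)methanone (target)
Conditions: HF·pyridine, pyridine, THF, 0 °C to rt
Reagents that add atoms: none
Why: Fluoride cleavage of the Si–O bond; the acidic, buffered fluoride source avoids the basic conditions of Bu4NF that could enolise C3, and no ring stereocentre is involved.

## Compound list

1 | (R)-2,2-dimethyl-1,3-dioxolane-4-carbaldehyde | O=C[C@H]1COC(C)(C)O1 | starting material
2 | methyl bis(2,2,2-trifluoroethyl)phosphonoacetate | COC(=O)CP(=O)(OCC(F)(F)F)OCC(F)(F)F | starting material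
3 | methyl (2Z)-3-[(4S)-2,2-dimethyl-1,3-dioxolan-4-yl]prop-2-enoate | COC(=O)/C=C\[C@H]1COC(C)(C)O1 | intermediate
4 | (2Z)-3-[(4S)-2,2-dimethyl-1,3-dioxolan-4-yl]prop-2-en-1-ol | OC/C=C\[C@H]1COC(C)(C)O1 | intermediate
5 | tert-butyl({(2Z)-3-[(4S)-2,2-dimethyl-1,3-dioxolan-4-yl]prop-2-en-1-yl}oxy)diphenylsilane | CC(C)(C)[Si](OC/C=C\[C@H]1COC(C)(C)O1)(c1ccccc1)c1ccccc1 | intermediate
6 | (2S,3Z)-5-[(tert-butyldiphenylsilyl)oxy]pent-3-ene-1,2-diol | OC[C@@H](O)/C=C\CO[Si](c1ccccc1)(c1ccccc1)C(C)(C)C | intermediate
7 | 3,4-dimethoxybenzaldehyde | COc1ccc(C=O)cc1OC | starting material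
8 | (4S)-4-{(1Z)-3-[(tert-butyldiphenylsilyl)oxy]prop-1-en-1-yl}-2-(3,4-dimethoxyphenyl)-1,3-dioxolane, both epimers at the acetal carbon | COc1ccc(C2OC[C@H](/C=C\CO[Si](c3ccccc3)(c3ccccc3)C(C)(C)C)O2)cc1OC | intermediate
9 | (3R,4R,5R)-4-{[(tert-butyldiphenylsilyl)oxy]methyl}-5-(3,4-dimethoxyphenyl)oxolane-3-carbaldehyde | COc1ccc([C@@H]2OC[C@H](C=O)[C@@H]2CO[Si](c3ccccc3)(c3ccccc3)C(C)(C)C)cc1OC | intermediate
10 | 3,4,5-trimethoxyphenylmagnesium bromide | COc1cc([Mg]Br)cc(OC)c1OC | starting material
11 | [(3R,4R,5R)-4-{[(tert-butyldiphenylsilyl)oxy]methyl}-5-(3,4-dimethoxyphenyl)oxolan-3-yl](3,4,5-trimethoxyphenyl)methanol, both carbinol epimers | COc1ccc([C@@H]2OC[C@H](C(O)c3cc(OC)c(OC)c(OC)c3)[C@@H]2CO[Si](c3ccccc3)(c3ccccc3)C(C)(C)C)cc1OC | intermediate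
12 | [(3R,4R,5R)-4-{[(tert-butyldiphenylsilyl)oxy]methyl}-5-(3,4-dimethoxyphenyl)oxolan-3-yl](3,4,5-trimethoxyphenyl)methanone | COc1ccc([C@@H]2OC[C@H](C(=O)c3cc(OC)c(OC)c(OC)c3)[C@@H]2CO[Si](c3ccccc3)(c3ccccc3)C(C)(C)C)cc1OC | intermediate
13 | [(3R,4R,5R)-5-(3,4-dimethoxyphenyl)-4-(hydroxymethyl)oxolan-3-yl](3,4,5-trimethoxyphenyl)methanone | COc1ccc([C@@H]2OC[C@H](C(=O)c3cc(OC)c(OC)c(OC)c3)[C@@H]2CO)cc1OC | target

## Step count and least certain steps

Total step count: 9. Longest linear sequence: 9 steps (1 to 13); 2, 7 and 10 enter as purchased materials.

Step 6 (key step). What may go wrong: slow C–C bond formation. The oxocarbenium ion is strongly stabilised by the dimethoxyphenyl ring and the alkene is deactivated by two allylic C–O bonds, so warming may be needed. At higher temperature the Lewis acid can enolise the new aldehyde (loss of the C3 configuration), re-ionise the benzylic C5–O1 bond (loss of the C5 configuration), or let a boat or stepwise 2-oxonia-Cope/aldol pathway compete (loss of the C4 or C3 relationship). If the chair preference at the carbinol carbon were the reverse of that argued, the remedy would be the enantiomer of 1.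

Fallback, setting out from 7 and returning at 12: the triad is set by hydrogen addition, not by C–C bond formation. An asymmetric SE2′ allenylation of 7 with the propargylic boron reagent derived from 4-bromobut-2-yn-1-yl tert-butyldiphenylsilyl ether and a chiral stilbenediamine bis-sulfonamide controller would give allenol F1. The indium-mediated Barbier addition gives the racemate if resolution is preferred. I2 and NaHCO3 in MeCN would close F1 by 5-endo iodo-etherification to vinyl iodide F2. Carbonylative Suzuki coupling of F2 with 3,4,5-trimethoxyphenylboronic acid (PdCl2(PPh3)2, CO, K2CO3, anisole, 80 °C) would give enone F3. Hydrogen with [Ir(cod)(PCy3)(py)]PF6 in CH2Cl2 (or Pd/C in EtOAc) should then add syn to the tetrasubstituted alkene of F3 from the face opposite the aryl group, which gives 12.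

Step 7. What may go wrong: deprotonation of the hindered all-cis aldehyde at C3 by the Grignard reagent in competition with addition, leading to epimerisation at C3 and recovered aldehyde.

Fallback, setting out from 9 and returning at 13: HF·pyridine removes the silyl group first, and the liberated cis hydroxymethyl group closes onto the aldehyde to give bicyclic lactol F4. In F4 the formyl carbon is masked and the cis ring fusion holds C3 in place. Excess 10 (3 equiv, THF, −40 °C) then opens the magnesium lactolate and adds to the aldehyde as it is released, giving diol F5. MnO2 in CH2Cl2 oxidises only the benzylic secondary alcohol of F5 and gives 13 without a separate deprotection.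

Step 1. What may go wrong: incomplete Z selectivity and partial racemisation of the alpha-alkoxy aldehyde by the amide base. Any E alkene carried forward would give the C4 epimer in step 6, and any loss of enantiopurity is carried through to 13.

Fallback, setting out from 1 and returning at 4: the Z geometry is made by syn hydrogenation of an alkyne. Ohira–Bestmann homologation of 1 (dimethyl (1-diazo-2-oxopropyl)phosphonate, K2CO3, MeOH) gives alkyne F6. Deprotonation with n-BuLi and addition to paraformaldehyde gives propargylic alcohol F7. Semi-hydrogenation over Pd/CaCO3 poisoned with Pb(OAc)2 and quinoline gives 4.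

## Further compounds

F1 | step 6 | (1S)-2-{[(tert-butyldiphenylsilyl)oxy]methyl}-1-(3,4-dimethoxyphenyl)buta-2,3-dien-1-ol | COc1ccc([C@H](O)C(CO[Si](c2ccccc2)(c2ccccc2)C(C)(C)C)=C=C)cc1OC
F2 | step 6 | tert-butyl{[(2S)-2-(3,4-dimethoxyphenyl)-4-iodo-2,5-dihydrofuran-3-yl]methoxy}diphenylsilane | COc1ccc([C@@H]2OCC(I)=C2CO[Si](c3ccccc3)(c3ccccc3)C(C)(C)C)cc1OC
F3 | step 6 | [(5S)-4-{[(tert-butyldiphenylsilyl)oxy]methyl}-5-(3,4-dimethoxyphenyl)-2,5-dihydrofuran-3-yl](3,4,5-trimethoxyphenyl)methanone | COc1ccc([C@@H]2OCC(C(=O)c3cc(OC)c(OC)c(OC)c3)=C2CO[Si](c3ccccc3)(c3ccccc3)C(C)(C)C)cc1OC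
F4 | step 7 | (1R,5R,6R)-6-(3,4-dimethoxyphenyl)-3,7-dioxabicyclo[3.3.0]octan-2-ol, both anomers | COc1ccc([C@@H]2OC[C@@H]3C(O)OC[C@H]23)cc1OC
F5 | step 7 | [(3R,4R,5R)-5-(3,4-dimethoxyphenyl)-4-(hydroxymethyl)oxolan-3-yl](3,4,5-trimethoxyphenyl)methanol, both carbinol epimers | COc1ccc([C@@H]2OC[C@H](C(O)c3cc(OC)c(OC)c(OC)c3)[C@@H]2CO)cc1OC
F6 | step 1 | (4S)-4-ethynyl-2,2-dimethyl-1,3-dioxolane | C#C[C@H]1COC(C)(C)O1
F7 | step 1 | 3-[(4S)-2,2-dimethyl-1,3-dioxolan-4-yl]prop-2-yn-1-ol | OCC#C[C@H]1COC(C)(C)O1
A1 | alternative 1 | trans-3-[(3,4-dimethoxyphenyl)(hydroxy)methyl]-4-[2-(3,4,5-trimethoxyphenyl)-1,3-dithian-2-yl]oxolan-2-one, one enantiomer drawn, carbinol centre undefined | O=C1OC[C@H](C2(c3cc(OC)c(OC)c(OC)c3)SCCCS2)[C@H]1C(O)c1ccc(OC)c(OC)c1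
A2 | alternative 2 | [(5S)-5-(3,4-dimethoxyphenyl)-4-(hydroxymethyl)-2,5-dihydrofuran-3-yl](3,4,5-trimethoxyphenyl)methanone | COc1ccc([C@@H]2OCC(C(=O)c3cc(OC)c(OC)c(OC)c3)=C2CO)cc1OC
A3 | alternative 3 | methyl (5R)-2-(3,4-dimethoxyphenyl)-4,5-dihydro-1,3-dioxepine-5-carboxylate, both epimers at the acetal carbon | COC(=O)[C@H]1COC(OC=C1)c1ccc(OC)c(OC)c1
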